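**Retrosynthetic overview**
1. Target ⇒ C8–O ester bond: 8α-alcohol 23 plus the silyl-protected (R)-side-chain acid 31 (from (R)-3-hydroxybutyrolactone); one global desilylation at the end.
2. 23 ⇒ enal/allyl bromide 20: a single CrCl2 allylation closes the ten-membered carbocycle (C6–C7) and then, in the same flask, the γ-lactone (C6–O–C12). These are the only rings and they are formed last.
3. 20 ⇒ α-silyloxy aldehyde 16 (Morita–Baylis–Hillman, oxidation, bromide). Key disconnection is the C8–O bond: enantioselective α-silyloxylation of aldehyde 13 sets C8, which then directs C7 and C6.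
4. 13 ⇒ diene Weinreb amide 7 + ynoate 10 (hydroboration, then copper-catalysed syn addition; fixes the 4,5-alkene and brings O-15). 7 ⇒ Johnson–Claisen rearrangement of dienol 3 (fixes the 1(10)-alkene).

Assumption: the target is read as the 4′-O-acetate of the germacranolide cnicin, (6R,7R,8S,3′R), with both ring alkenes of the trans-cyclodecene (costunolide) type; the preparation of peroxide 15 is counted as a step.

**Route**

Step 1
Reactants: 1 methacrolein; 2 vinylmagnesium bromide
Product: 3 2-methylpenta-1,4-dien-3-ol (racemic)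
Conditions: CH2=CHMgBr (1.1 equiv), THF, −78 to 0 °C; aq. NH4Cl
Reagents that add atoms: none
Why: Grignard 1,2-addition to an enal; the carbinol centre is destroyed in step 2, so no stereocontrol is needed.

Step 2
Reactants: 3 2-methylpenta-1,4-dien-3-ol; 4 triethyl orthoacetate
Product: 6 ethyl (4E)-4-methylhepta-4,6-dienoate, via ketene acetal 5 (not isolated)
Conditions: MeC(OEt)3 (5 equiv), EtCO2H (5 mol %), 140 °C, EtOH distilled off
Reagents that add atoms: none
Why: Johnson–Claisen rearrangement; the chair transition state with the vinyl group equatorial gives the E trisubstituted alkene (future C1=C10). The shift should run mainly through the more electron-rich isopropenyl arm, and the minor 6-methyl isomer is removed by distillation.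

Step 3
Reactants: 6 ethyl (4E)-4-methylhepta-4,6-dienoate
Product: 7 (4E)-N-methoxy-N,4-dimethylhepta-4,6-dienamide
Conditions: MeNH(OMe)·HCl (1.5 equiv), i-PrMgCl (3.0 equiv), THF, −20 to 0 °C
Reagents that add atoms: N,O-dimethylhydroxylamine hydrochloride, CNOC.Cl
Why: Weinreb amide formation by aminolysis of the ester with the magnesium amide; the amide lets step 6 stop at the aldehyde at C7.

Step 4
Reactants: 8 tert-butyldimethyl(prop-2-yn-1-yloxy)silane
Product: 10 methyl 4-(tert-butyldimethylsilyloxy)but-2-ynoate, via lithium acetylide 9 (not isolated)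
Conditions: n-BuLi (1.05 equiv), THF, −78 °C; ClCO2Me, −78 to 0 °C
Reagents that add atoms: methyl chloroformate, COC(=O)Cl
Why: C-acylation of a lithium acetylide with a chloroformate; this gives the C4–C5–C6/C15 unit with O-15 already protected.

Step 5
Reactants: 7 (4E)-N-methoxy-N,4-dimethylhepta-4,6-dienamide; 10 methyl 4-(tert-butyldimethylsilyloxy)but-2-ynoate
Product: 12 methyl (2Z,6E)-3-[(tert-butyldimethylsilyloxy)methyl]-10-[methoxy(methyl)amino]-7-methyl-10-oxodeca-2,6-dienoate, via alkylborane 11 (not isolated)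
Conditions: 9-BBN-H (1.1 equiv), THF, 0 °C to rt; then 10, CuOAc (5 mol %), P(OPh)3 (10 mol %), KOt-Bu (10 mol %), t-BuOH (1 equiv), dioxane, 40 °C
Reagents that add atoms: none
Why: Anti-Markovnikov hydroboration of the terminal alkene of the diene, then copper-catalysed conjugate addition of the alkylborane to the ynoate. Syn carbocupration and protonation with retention put the new alkyl group cis to H, so CH2OTBS is cis to the ester (the 4,5-alkene geometry of the target).

Step 6
Reactants: 12 methyl (2Z,6E)-3-[(tert-butyldimethylsilyloxy)methyl]-10-[methoxy(methyl)amino]-7-methyl-10-oxodeca-2,6-dienoate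
Product: 13 (4E,8Z)-8-[(tert-butyldimethylsilyloxy)methyl]-10-hydroxy-4-methyldeca-4,8-dienal
Conditions: i-Bu2AlH (3.5 equiv), CH2Cl2, −78 °C; aq. potassium sodium tartrate
Reagents that add atoms: none
Why: Hydride reduction; the Weinreb amide stops at the aldehyde (chelated tetrahedral intermediate) while the enoate goes to the allylic alcohol. C6 stays at the alcohol level so the Z alkene cannot isomerise during the amine-catalysed steps.

Step 7
Reactants: 14 hydrogen peroxide–urea
Product: 15 bis(triethylsilyl) peroxide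
Conditions: Et3SiCl (2.1 equiv), DABCO (2.1 equiv), CH2Cl2, 0 °C; filtration, short-path distillation
Reagents that add atoms: chlorotriethylsilane, CC[Si](Cl)(CC)CC
Why: O-silylation of hydrogen peroxide, the method used for the trimethylsilyl analogue.

Step 8
Reactants: 13 (4E,8Z)-8-[(tert-butyldimethylsilyloxy)methyl]-10-hydroxy-4-methyldeca-4,8-dienal; 15 bis(triethylsilyl) peroxide
Product: 16 (2S,4E,8Z)-8-[(tert-butyldimethylsilyloxy)methyl]-10-hydroxy-4-methyl-2-(triethylsilyloxy)deca-4,8-dienal
Conditions: 15 (1.3 equiv), (S)-α,α-diphenylprolinol trimethylsilyl ether (10 mol %), PhCO2H (10 mol %), THF, 0 °C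
Reagents that add atoms: none
Why: Proposed new method: the E-enamine formed from 13 and the prolinol silyl ether attacks one peroxide oxygen of 15 in a substitution at oxygen, on the face anti to the diaryl(silyloxy)methyl group, while the departing Et3SiO− is protonated by the benzoic acid co-catalyst; hydrolysis of the α-silyloxy iminium ion releases the (2S)-aldehyde with the C8–O bond formed and already capped as its triethylsilyl ether, and this centre later directs C7 and C6; the closest known reaction type is the enamine-catalysed α-benzoyloxylation of aldehydes with dibenzoyl peroxide (same attack on an O–O bond, same catalysts and facial sense), together with electrophilic oxygen transfer from bis(trimethylsilyl) peroxide to carbanions.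

Step 9
Reactants: 16 (2S,4E,8Z)-8-[(tert-butyldimethylsilyloxy)methyl]-10-hydroxy-4-methyl-2-(triethylsilyloxy)deca-4,8-dienal; 17 methyl acrylate
Product: 18 methyl (4S,6E,10Z)-10-[(tert-butyldimethylsilyloxy)methyl]-3,12-dihydroxy-6-methyl-2-methylidene-4-(triethylsilyloxy)dodeca-6,10-dienoate (C3 epimers)
Conditions: methyl acrylate (10 equiv, neat), DABCO (1.0 equiv), rt, 48 h
Reagents that add atoms: none
Why: Morita–Baylis–Hillman reaction; α-silyloxy aldehydes are activated acceptors. The new carbinol (C7) becomes sp2 in step 11, so its configuration does not matter.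

Step 10
Reactants: 18 methyl (4S,6E,10Z)-10-[(tert-butyldimethylsilyloxy)methyl]-3,12-dihydroxy-6-methyl-2-methylidene-4-(triethylsilyloxy)dodeca-6,10-dienoate
Product: 19 methyl (4S,6E,10Z)-10-[(tert-butyldimethylsilyloxy)methyl]-3-hydroxy-6-methyl-2-methylidene-12-oxo-4-(triethylsilyloxy)dodeca-6,10-dienoate
Conditions: TEMPO (10 mol %), PhI(OAc)2 (1.2 equiv), CH2Cl2, rt
Reagents that add atoms: none
Why: Oxoammonium oxidation, selective for the primary allylic alcohol over the hindered, electron-poor secondary carbinol; near-neutral conditions keep the Z enal.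

Step 11
Reactants: 19 methyl (4S,6E,10Z)-10-[(tert-butyldimethylsilyloxy)methyl]-3-hydroxy-6-methyl-2-methylidene-12-oxo-4-(triethylsilyloxy)dodeca-6,10-dienoate
Product: 20 methyl (2Z,4S,6E,10Z)-2-(bromomethyl)-10-[(tert-butyldimethylsilyloxy)methyl]-6-methyl-12-oxo-4-(triethylsilyloxy)dodeca-2,6,10-trienoate
Conditions: NBS (1.3 equiv), Me2S (1.5 equiv), CH2Cl2, 0 °C to rt
Reagents that add atoms: N-bromosuccinimide, O=C1CCC(=O)N1Br
Why: Corey–Kim-type activation of the Baylis–Hillman alcohol and SN2′ delivery of bromide give the thermodynamically preferred (Z)-2-(bromomethyl)enoate; C8 is not touched.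

Step 12
Reactants: 20 methyl (2Z,4S,6E,10Z)-2-(bromomethyl)-10-[(tert-butyldimethylsilyloxy)methyl]-6-methyl-12-oxo-4-(triethylsilyloxy)dodeca-2,6,10-trienoate
Product: 23 (1(10)E,4Z)-8α-hydroxy-15-(tert-butyldimethylsilyloxy)germacra-1(10),4,11(13)-trien-12,6α-olide, via hydroxy ester 21 (not isolated), via silyl lactone 22 (not isolated)
Conditions: CrCl2 (8 equiv), THF, 2 mM, slow addition, rt; aq. NH4Cl; then crude, PPTS (0.2 equiv), MeOH–CH2Cl2 (1:1), 0 °C
Reagents that add atoms: none
Why: Intramolecular Nozaki–Hiyama (Barbier-type) allylation. γ-Attack of the 2-(methoxycarbonyl)allylchromium on the enal forms C6–C7 and the ten-membered ring, and the chromium alkoxide closes the lactone. A crown-like chair transition state with C5, C8 and the silyloxy group pseudo-equatorial is expected to give the trans lactone with H-7 anti to both H-6 and H-8 (6R,7S relative to 8S). PPTS methanolysis then removes the secondary triethylsilyl ether and leaves the primary TBS ether.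

Step 13
Reactants: 24 (4R)-4-hydroxyoxolan-2-one
Product: 28 (4R)-4-hydroxy-3-methylideneoxolan-2-one, via dianion 25 (not isolated), via Mannich base 26 (not isolated), via ammonium iodide 27 (not isolated)
Conditions: LiN(i-Pr)2 (2.2 equiv), THF, −78 to −40 °C; Me2N=CH2 I, −78 °C to rt; aq. work-up; MeI, MeOH, rt; aq. NaHCO3, CH2Cl2
Reagents that add atoms: N,N-dimethylmethyleneiminium iodide, C=[N+](C)C.[I-]
Why: Alkylation of the β-hydroxy lactone dianion with Eschenmoser's salt, then quaternisation and elimination (α-methylenation); the alkoxide is not a leaving group, and the C3′ carbinol from the chiral pool is untouched.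

Step 14
Reactants: 28 (4R)-4-hydroxy-3-methylideneoxolan-2-one
Product: 29 (4R)-3-methylidene-4-(triethylsilyloxy)oxolan-2-one
Conditions: Et3SiCl (1.2 equiv), imidazole (2 equiv), CH2Cl2, 0 °C
Reagents that add atoms: chlorotriethylsilane, CC[Si](Cl)(CC)CC
Why: Standard silylation of the secondary alcohol so that it cannot be acylated in steps 15 and 16.

Step 15
Reactants: 29 (4R)-3-methylidene-4-(triethylsilyloxy)oxolan-2-one
Product: 31 (3R)-4-acetoxy-2-methylidene-3-(triethylsilyloxy)butanoic acid, via lithium carboxylate 30 (not isolated)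
Conditions: LiOH·H2O (1.05 equiv), THF–H2O (3:1), 0 °C; concentrate; Ac2O (1.2 equiv), pyridine, 0 °C; aq. KHSO4 work-up
Reagents that add atoms: lithium hydroxide, [Li+].[OH-]; acetic anhydride, CC(=O)OC(C)=O
Why: Lactone saponification followed by O-acetylation of the liberated primary alcohol on the carboxylate salt; acetylation blocks relactonisation and places the acetate that the target carries at O-4′.

Step 16
Reactants: 23 (1(10)E,4Z)-8α-hydroxy-15-(tert-butyldimethylsilyloxy)germacra-1(10),4,11(13)-trien-12,6α-olide; 31 (3R)-4-acetoxy-2-methylidene-3-(triethylsilyloxy)butanoic acid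
Product: 32 (1(10)E,4Z)-8α-{[(3R)-4-acetoxy-2-methylidene-3-(triethylsilyloxy)butanoyl]oxy}-15-(tert-butyldimethylsilyloxy)germacra-1(10),4,11(13)-trien-12,6α-olide
Conditions: 31 (1.5 equiv), EDC·HCl (2 equiv), DMAP (0.3 equiv), CH2Cl2, 0 °C to rt
Reagents that add atoms: none
Why: Steglich (carbodiimide/DMAP) esterification of the only free hydroxyl; the C8–O bond of the alcohol is not broken, so configuration is retained.

Step 17
Reactants: 32 (1(10)E,4Z)-8α-{[(3R)-4-acetoxy-2-methylidene-3-(triethylsilyloxy)butanoyl]oxy}-15-(tert-butyldimethylsilyloxy)germacra-1(10),4,11(13)-trien-12,6α-olide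
Product: 33 (1(10)E,4Z)-8α-{[(3R)-4-acetoxy-3-hydroxy-2-methylidenebutanoyl]oxy}-15-hydroxygermacra-1(10),4,11(13)-trien-12,6α-olide (target)
Conditions: HF·pyridine, pyridine, THF, 0 °C to rt
Reagents that add atoms: none
Why: Fluoride-mediated cleavage of both silyl ethers in one operation; the pyridine buffer protects the acid-sensitive cyclodecadiene, and the acetate and lactone are inert.

**Compound list**
1 | methacrolein (2-methylprop-2-enal) | CC(=C)C=O | starting material
2 | vinylmagnesium bromide | C=C[Mg]Br | starting material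
3 | 2-methylpenta-1,4-dien-3-ol (racemic) | CC(=C)C(O)C=C | intermediate
4 | triethyl orthoacetate | CCOC(C)(OCC)OCC | starting material
5 | 3-[(1-ethoxyethenyl)oxy]-2-methylpenta-1,4-diene (mixed ketene acetal) | C=C(OCC)OC(C=C)C(C)=C | intermediate
6 | ethyl (4E)-4-methylhepta-4,6-dienoate | CCOC(=O)CC/C(C)=C/C=C | intermediate
7 | (4E)-N-methoxy-N,4-dimethylhepta-4,6-dienamide | CON(C)C(=O)CC/C(C)=C/C=C | intermediate
8 | tert-butyldimethyl(prop-2-yn-1-yloxy)silane | C#CCO[Si](C)(C)C(C)(C)C | starting material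
9 | lithium acetylide of 8 | [Li]C#CCO[Si](C)(C)C(C)(C)C | intermediate
10 | methyl 4-(tert-butyldimethylsilyloxy)but-2-ynoate | COC(=O)C#CCO[Si](C)(C)C(C)(C)C | intermediate
11 | (4E)-7-(9-borabicyclo[3.3.1]nonan-9-yl)-N-methoxy-N,4-dimethylhept-4-enamide | CON(C)C(=O)CC/C(C)=C/CCB1C2CCCC1CCC2 | intermediate
12 | methyl (2Z,6E)-3-[(tert-butyldimethylsilyloxy)methyl]-10-[methoxy(methyl)amino]-7-methyl-10-oxodeca-2,6-dienoate | COC(=O)/C=C(\CO[Si](C)(C)C(C)(C)C)CC/C=C(\C)CCC(=O)N(C)OC | intermediate
13 | (4E,8Z)-8-[(tert-butyldimethylsilyloxy)methyl]-10-hydroxy-4-methyldeca-4,8-dienal | O=CCC/C(C)=C/CC/C(CO[Si](C)(C)C(C)(C)C)=C/CO | intermediate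
14 | hydrogen peroxide–urea (1:1) | NC(N)=O.OO | starting material
15 | bis(triethylsilyl) peroxide | CC[Si](CC)(CC)OO[Si](CC)(CC)CC | intermediate
16 | (2S,4E,8Z)-8-[(tert-butyldimethylsilyloxy)methyl]-10-hydroxy-4-methyl-2-(triethylsilyloxy)deca-4,8-dienal | O=C[C@@H](O[Si](CC)(CC)CC)C/C(C)=C/CC/C(CO[Si](C)(C)C(C)(C)C)=C/CO | intermediate
17 | methyl acrylate | C=CC(=O)OC | starting material
18 | methyl (4S,6E,10Z)-10-[(tert-butyldimethylsilyloxy)methyl]-3,12-dihydroxy-6-methyl-2-methylidene-4-(triethylsilyloxy)dodeca-6,10-dienoate (C3 epimers) | COC(=O)C(=C)C(O)[C@@H](O[Si](CC)(CC)CC)C/C(C)=C/CC/C(CO[Si](C)(C)C(C)(C)C)=C/CO | intermediate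
19 | methyl (4S,6E,10Z)-10-[(tert-butyldimethylsilyloxy)methyl]-3-hydroxy-6-methyl-2-methylidene-12-oxo-4-(triethylsilyloxy)dodeca-6,10-dienoate (C3 epimers) | COC(=O)C(=C)C(O)[C@@H](O[Si](CC)(CC)CC)C/C(C)=C/CC/C(CO[Si](C)(C)C(C)(C)C)=C/C=O | intermediate
20 | methyl (2Z,4S,6E,10Z)-2-(bromomethyl)-10-[(tert-butyldimethylsilyloxy)methyl]-6-methyl-12-oxo-4-(triethylsilyloxy)dodeca-2,6,10-trienoate | COC(=O)/C(CBr)=C/[C@@H](O[Si](CC)(CC)CC)C/C(C)=C/CC/C(CO[Si](C)(C)C(C)(C)C)=C/C=O | intermediate
21 | methyl (1(10)E,4Z)-6α-hydroxy-8α-(triethylsilyloxy)-15-(tert-butyldimethylsilyloxy)germacra-1(10),4,11(13)-trien-12-oate (7α-H; formed as its trivalent chromium alkoxide) | COC(=O)C(=C)[C@H]1[C@H](O)/C=C(\CO[Si](C)(C)C(C)(C)C)CC/C=C(\C)C[C@@H]1O[Si](CC)(CC)CC | intermediate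
22 | (1(10)E,4Z)-8α-(triethylsilyloxy)-15-(tert-butyldimethylsilyloxy)germacra-1(10),4,11(13)-trien-12,6α-olide (7α-H) | C=C1C(=O)O[C@@H]2/C=C(\CO[Si](C)(C)C(C)(C)C)CC/C=C(\C)C[C@H](O[Si](CC)(CC)CC)[C@@H]12 | intermediate
23 | (1(10)E,4Z)-8α-hydroxy-15-(tert-butyldimethylsilyloxy)germacra-1(10),4,11(13)-trien-12,6α-olide (6R,7R,8S) | C=C1C(=O)O[C@@H]2/C=C(\CO[Si](C)(C)C(C)(C)C)CC/C=C(\C)C[C@H](O)[C@@H]12 | intermediate
24 | (4R)-4-hydroxyoxolan-2-one ((R)-3-hydroxy-γ-butyrolactone) | O=C1C[C@@H](O)CO1 | starting material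
25 | dilithium alkoxide–enolate of 24 | [Li]OC1=C[C@@H](O[Li])CO1 | intermediate
26 | (4R)-3-[(dimethylamino)methyl]-4-hydroxyoxolan-2-one (mainly 3,4-trans) | O=C1C(CN(C)C)[C@@H](O)CO1 | intermediate
27 | [(4R)-4-hydroxy-2-oxooxolan-3-yl]methyl-trimethylammonium iodide | O=C1C(C[N+](C)(C)C)[C@@H](O)CO1.[I-] | intermediate
28 | (4R)-4-hydroxy-3-methylideneoxolan-2-one | O=C1C(=C)[C@@H](O)CO1 | intermediate
29 | (4R)-3-methylidene-4-(triethylsilyloxy)oxolan-2-one | O=C1C(=C)[C@@H](O[Si](CC)(CC)CC)CO1 | intermediate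
30 | lithium (3R)-4-hydroxy-2-methylidene-3-(triethylsilyloxy)butanoate | [Li+].[O-]C(=O)C(=C)[C@@H](O[Si](CC)(CC)CC)CO | intermediate
31 | (3R)-4-acetoxy-2-methylidene-3-(triethylsilyloxy)butanoic acid | OC(=O)C(=C)[C@@H](O[Si](CC)(CC)CC)COC(C)=O | intermediate
32 | (1(10)E,4Z)-8α-{[(3R)-4-acetoxy-2-methylidene-3-(triethylsilyloxy)butanoyl]oxy}-15-(tert-butyldimethylsilyloxy)germacra-1(10),4,11(13)-trien-12,6α-olide | C=C1C(=O)O[C@@H]2/C=C(\CO[Si](C)(C)C(C)(C)C)CC/C=C(\C)C[C@H](OC(=O)C(=C)[C@@H](O[Si](CC)(CC)CC)COC(C)=O)[C@@H]12 | intermediate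
33 | (1(10)E,4Z)-8α-{[(3R)-4-acetoxy-3-hydroxy-2-methylidenebutanoyl]oxy}-15-hydroxygermacra-1(10),4,11(13)-trien-12,6α-olide (6R,7R,8S,3′R) | C=C1C(=O)O[C@@H]2/C=C(\CO)CC/C=C(\C)C[C@H](OC(=O)C(=C)[C@@H](O)COC(C)=O)[C@@H]12 | target

**Step count and risks**

Total step count: 17. Longest linear sequence: 12 (steps 1, 2, 3, 5, 6, 8, 9, 10, 11, 12, 16, 17).

Steps most likely to fail:

Step 8 (the new α-silyloxylation). The silyl peroxide may be too weak an oxygen electrophile, or may silylate the catalyst instead. The fallback uses known chemistry, sets out from 13 and comes back at 19. D-Proline-catalysed α-aminoxylation of 13 with nitrosobenzene (CHCl3, 4 °C), reduced in the same flask with NaBH4, gives (2S,4E,8Z)-2-(anilinooxy)-8-[(tert-butyldimethylsilyloxy)methyl]-4-methyldeca-4,8-diene-1,10-diol F1. Zn dust in AcOH–EtOH cleaves the N–O bond to the triol F2. Et3SiCl and imidazole give the tris(triethylsilyl) ether F3. Swern oxidation ((COCl)2, DMSO, Et3N), which turns primary but not secondary triethylsilyl ethers directly into aldehydes, gives the dialdehyde F4. Morita–Baylis–Hillman reaction of F4 with 17 (DABCO), selective for the activated α-silyloxy aldehyde over the hindered enal, gives 19.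

Step 12 (macrocyclisation). Oligomerisation, the wrong C6/C7 diastereomer, or 1,4-elimination of the δ-silyloxy group from the allylmetal could intervene.

Step 9 (Morita–Baylis–Hillman reaction on the α-silyloxy aldehyde). The reaction may be slow, and the amine base may epimerise C8 or move the silyl group. The fallback sets out from 16 and comes back at 18. Hydroalumination of methyl propiolate with i-Bu2AlH in THF–HMPA gives methyl 2-(diisobutylalumanyl)prop-2-enoate F5. Adding 16 to F5 (2.5 equiv, 0 °C; the first equivalent is consumed by the free hydroxyl) gives 18 by direct carbonyl addition, without any amine.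

**Further compounds**
F1 | step 8 | (2S,4E,8Z)-2-(anilinooxy)-8-[(tert-butyldimethylsilyloxy)methyl]-4-methyldeca-4,8-diene-1,10-diol | OC[C@@H](ONc1ccccc1)C/C(C)=C/CC/C(CO[Si](C)(C)C(C)(C)C)=C/CO
F2 | step 8 | (2S,4E,8Z)-8-[(tert-butyldimethylsilyloxy)methyl]-4-methyldeca-4,8-diene-1,2,10-triol | OC[C@@H](O)C/C(C)=C/CC/C(CO[Si](C)(C)C(C)(C)C)=C/CO
F3 | step 8 | (2S,4E,8Z)-8-[(tert-butyldimethylsilyloxy)methyl]-4-methyl-1,2,10-tris(triethylsilyloxy)deca-4,8-diene | CC[Si](CC)(CC)OC[C@@H](O[Si](CC)(CC)CC)C/C(C)=C/CC/C(CO[Si](C)(C)C(C)(C)C)=C/CO[Si](CC)(CC)CC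
F4 | step 8 | (2S,4E,8Z)-8-[(tert-butyldimethylsilyloxy)methyl]-4-methyl-2-(triethylsilyloxy)deca-4,8-dienedial | O=C[C@@H](O[Si](CC)(CC)CC)C/C(C)=C/CC/C(CO[Si](C)(C)C(C)(C)C)=C/C=O
F5 | step 9 | methyl 2-(diisobutylalumanyl)prop-2-enoate | COC(=O)C(=C)[Al](CC(C)C)CC(C)C
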